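**Plan**
Numbering (germacrane type): C3 carries the angelate, C2 is the ring CH2, C1=C10(Me) is the Z alkene, C4(Me)=C5 is the E alkene, C6 carries the acetate, C7 carries the isopropyl group.
Cuts, in order: angelate C–O, C3–H (back to the C3 ketone), ring bond C1–C2, chain bond C9–C10, chain bond C6–C7.
Enabling feature: in the ten-membered ring, C2 lies between carbinol C3 and vinyl C1. At the ketone level C1=C10/C2/C3=O is therefore a β,γ-enone, and C2 can be an α-diazoketone carbon that binds a boron held on C1 and takes over the alkenyl group as N2 leaves (boron as a temporary eleventh ring atom).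
Forward: chain C2–C9 by allylboration of a keto-enal, C10/C1 added as a Z-bromopropenylboronate, diazo transfer, ring closure, ketone reduction, angeloylation. Only one ring arises.
Stereochemistry: C6/C7 come from one chiral-acid-catalysed anti allylboration, the E alkene from a furan-derived enal, the Z alkene from syn-bromoboration of propyne carried on with retention, and C3 from a catalyst-controlled reduction.

Key step: step 12

Assumption: (R)-TRIP phosphoric acid is taken to send the allyl group to the Re face of the aldehyde, as with simple aryl and alkenyl aldehydes; if the sense is opposite, the (S)-acid is used.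

Step 1
Reactants: 1 2,3-dimethylfuran
Product: 3 (E)-3-methyl-4-oxopent-2-enal, via (Z)-3-methyl-4-oxopent-2-enal 2 (not isolated)
Conditions: NBS, NaHCO3, acetone/H2O, −15 °C; then pyridine, rt
Reagents that add atoms: water O
Why: Oxidative furan ring opening (first stage of an Achmatowicz-type oxidation) should give the cis keto-enal 2, and pyridine-catalysed addition–elimination should relax it to the less crowded E isomer, in which acetyl and formyl are trans as C3 and C6 must be in the target.

Step 2
Reactants: 4 3-methylbut-1-yne; 5 pinacolborane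
Product: 6 (E)-4,4,5,5-tetramethyl-2-(3-methylbut-1-en-1-yl)-1,3,2-dioxaborolane
Conditions: Cp2ZrHCl (5 mol %), Et3N (10 mol %), neat, 60 °C (sealed)
Reagents that add atoms: none
Why: Zirconium-catalysed syn hydroboration of the terminal alkyne places boron on the terminal carbon and should give the E-alkenylboronate.

Step 3
Reactants: 6 (E)-alkenylboronate
Product: 8 (E)-4,4,5,5-tetramethyl-2-(4-methylpent-2-en-1-yl)-1,3,2-dioxaborolane, via chloromethyl boronate complex 7 (not isolated)
Conditions: BrCH2Cl, n-BuLi, THF, −78 °C to rt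
Reagents that add atoms: bromochloromethane ClCBr; n-butyllithium [Li]CCCC (lithium only in 7)
Why: Matteson homologation, in which chloromethyllithium adds to boron and the alkenyl group shifts with loss of chloride, inserts one CH2 and keeps the E geometry.

Step 4
Reactants: 3 (E)-3-methyl-4-oxopent-2-enal; 8 (E)-allylboronate
Product: 10 (3E,5R,6R)-5-hydroxy-3-methyl-6-(propan-2-yl)octa-3,7-dien-2-one, via pinacol borate ester 9 (not isolated)
Conditions: (R)-TRIP phosphoric acid (5 mol %), 4 Å MS, toluene, −30 °C; aqueous work-up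
Reagents that add atoms: none
Why: Chiral-phosphoric-acid-catalysed allylboration runs through a closed chair transition state, so the E-boronate should give the anti C6/C7 pair and the (R)-acid should direct attack to the Re face of the aldehyde (R at C6), while the ketone is too unreactive to compete.

Step 5
Reactants: 10 homoallylic alcohol
Product: 11 (3E,5R,6R)-5-acetoxy-3-methyl-6-(propan-2-yl)octa-3,7-dien-2-one
Conditions: Ac2O, pyridine, DMAP (cat.), CH2Cl2, 0 °C to rt
Reagents that add atoms: acetic anhydride CC(=O)OC(C)=O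
Why: DMAP-catalysed acylation installs the C6 acetate of the target at once, so the oxygens at C6 and C3 never have to be told apart later.

Step 6
Reactants: 11 acetate; 5 pinacolborane
Product: 13 (3E,5R,6S)-5-acetoxy-8-hydroxy-3-methyl-6-(propan-2-yl)oct-3-en-2-one, via primary alkyl pinacolboronate 12 (not isolated)
Conditions: [Ir(cod)Cl]2 (1.5 mol %), dppe (3 mol %), CH2Cl2, rt; then NaBO3·4H2O, THF/H2O, rt
Reagents that add atoms: sodium perborate [Na+].[O-]OB=O
Why: Iridium-catalysed anti-Markovnikov hydroboration should take only the monosubstituted alkene (pinacolborane does not reduce ketones unaided and the trisubstituted enone alkene is inert), and perborate oxidises the C–B bond mildly enough for acetate and enone.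

Step 7
Reactants: 13 primary alcohol
Product: 14 (3E,5R,6S)-5-acetoxy-8-iodo-3-methyl-6-(propan-2-yl)oct-3-en-2-one
Conditions: I2, PPh3, imidazole, CH2Cl2, 0 °C
Reagents that add atoms: iodine [I][I]
Why: Appel-type iodination replaces the primary hydroxyl by SN2 displacement of the alkoxyphosphonium ion and leaves enone and acetate alone.

Step 8
Reactants: 15 propyne
Product: 17 (Z)-2-(2-bromoprop-1-en-1-yl)-4,4,5,5-tetramethyl-1,3,2-dioxaborolane, via (Z)-2-bromoprop-1-enyldibromoborane 16 (not isolated)
Conditions: BBr3, CH2Cl2, −78 °C to rt; then pinacol, CH2Cl2, −78 °C to rt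
Reagents that add atoms: boron tribromide BrB(Br)Br; pinacol CC(C)(O)C(C)(C)O
Why: syn-Bromoboration of propyne puts boron on the terminal carbon cis to bromine, and esterification with pinacol fixes this Z geometry.

Step 9
Reactants: 14 primary iodide; 17 (Z)-bromopropenylboronate
Product: 19 (3E,5R,6S,9Z)-5-acetoxy-3,9-dimethyl-6-(propan-2-yl)-10-(4,4,5,5-tetramethyl-1,3,2-dioxaborolan-2-yl)deca-3,9-dien-2-one, via alkylzinc iodide 18 (not isolated)
Conditions: Zn dust, LiCl, THF, rt; then 17, Pd(P(t-Bu)3)2 (2 mol %), THF, rt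
Reagents that add atoms: zinc [Zn] (stays only in 18)
Why: In this Negishi coupling, oxidative addition of zerovalent palladium into the alkenyl C–Br bond should be far faster at rt than ionisation of the hindered allylic acetate, and coupling with retention should place C9 cis to boron (Z).

Step 10
Reactants: 19 methyl enone
Product: 21 (3E,5R,6S,9Z)-5-acetoxy-1-diazo-3,9-dimethyl-6-(propan-2-yl)-10-(4,4,5,5-tetramethyl-1,3,2-dioxaborolan-2-yl)deca-3,9-dien-2-one, via trifluoroacetyl ketone 20 (not isolated)
Conditions: LiN(SiMe3)2, THF, −78 °C; CF3CO2CH2CF3; then 4-acetamidobenzenesulfonyl azide, Et3N, H2O, MeCN, rt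
Reagents that add atoms: 4-acetamidobenzenesulfonyl azide CC(=O)Nc1ccc(cc1)S(=O)(=O)N=[N+]=[N-]; 2,2,2-trifluoroethyl trifluoroacetate FC(F)(F)COC(=O)C(F)(F)F (stays only in 20)
Why: Detrifluoroacetylative Regitz-type diazo transfer (kinetic deprotonation of the methyl group, C-trifluoroacetylation, then diazo transfer with loss of the activating acyl group) is the standard entry to α'-diazo enones and leaves pinacolboronate and acetate untouched.

Step 11
Reactants: 21 diazoketone pinacolboronate
Product: 22 potassium [(1Z,5S,6R,7E)-6-acetoxy-10-diazo-2,8-dimethyl-9-oxo-5-(propan-2-yl)deca-1,7-dien-1-yl]trifluoroborate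
Conditions: KF (aq.), L-(+)-tartaric acid, MeCN/THF, rt, minutes; filter, evaporate
Reagents that add atoms: potassium fluoride [K+].[F-]
Why: Fluoride/tartaric acid exchange converts the inert pinacolboronate into the trifluoroborate within minutes, and precipitation of the bitartrate keeps the medium only weakly acidic so that the diazoketone should survive.

Step 12
Reactants: 22 diazoketone trifluoroborate
Product: 26 (1R,2E,6Z,10S)-3,7-dimethyl-4-oxo-10-(propan-2-yl)cyclodeca-2,6-dien-1-yl acetate, via alkenyldifluoroborane 23 (not isolated), via eleven-membered diazonium borate 24 (not isolated), via ring-contracted alpha-boryl ketone 25 (not isolated)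
Conditions: 22 in THF added over 10 h to Me3SiCl (3 equiv), 2,6-di-tert-butylpyridine (1.5 equiv), CH2Cl2 (final 1 mM), −20 °C to rt; then pH 7 buffer
Reagents that add atoms: none
Why: Proposed new method: Me3SiCl strips one fluoride from 22 and sets free the Lewis-acidic alkenyldifluoroborane 23 at high dilution, the nucleophilic diazo carbon C2 binds to boron (borate 24), the alkenyl carbon C1 shifts from boron to C2 anti to the departing N2 (25), and hydrolysis at C2 gives 26. The closest known reaction type is the Hooz reaction (1,2-shift of an organoborane onto an α-diazocarbonyl compound), known between separate molecules for alkenyldihaloboranes, alkenylboroxines and Me3SiCl-activated trifluoroborates, but not as a ring closure. Mode of closure: reversible B–C coordination first closes an eleven-membered boracycle, which a three-centre 1,2-shift contracts to the ten-membered carbocycle, and the irreversible loss of N2 pays for the medium-ring strain. No stereocentre is created (C2 ends as CH2), the sp2 carbon migrates with retention so that the Z geometry set in 17 passes into the ring, and C6 and C7 are not touched. The step needs attack of C2 at boron to outrun conjugate alkenyl transfer to C5 (seven-membered ring), oligomerisation and acid attack on the diazo group: the alkenyl group is the only carbon ligand and fluoride is a poor migrating group, the fast diazo–borane reaction is favoured at low temperature, slow addition keeps 23 dilute, and the hindered pyridine takes up HCl. Kinetic protonation at the boron-bearing C2 without base should give the β,γ-enone, so C1=C10 does not move into conjugation.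

Step 13
Reactants: 26 macrocyclic ketone
Product: 28 (1R,2E,4S,6Z,10S)-4-hydroxy-3,7-dimethyl-10-(propan-2-yl)cyclodeca-2,6-dien-1-yl acetate, via catechol borate ester 27 (not isolated)
Conditions: (R)-Me-CBS oxazaborolidine (0.5 equiv), catecholborane, toluene, −78 °C; aqueous work-up
Reagents that add atoms: catecholborane [H]B1Oc2ccccc2O1 (stays only in 27)
Why: In the Corey–Bakshi–Shibata reduction the ketone should bind with the alkenyl arm C4 as the large group and the CH2 arm C2 as the small group, so the (R)-catalyst should deliver hydride 1,2 to give the S carbinol at C3, with acetate and alkenes inert at −78 °C.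

Step 14
Reactants: 28 allylic alcohol
Product: 30 (1S,2E,4R,5S,8Z)-4-acetoxy-2,8-dimethyl-5-(propan-2-yl)cyclodeca-2,8-dien-1-yl (2Z)-2-methylbut-2-enoate, via lithium alkoxide 29 (not isolated)
Conditions: LiN(SiMe3)2, THF, −78 °C; angelic anhydride, −78 to 0 °C
Reagents that add atoms: angelic anhydride C/C=C(/C)C(=O)OC(=O)/C(C)=C\C; lithium hexamethyldisilazide [Li+].C[Si](C)(C)[N-][Si](C)(C)C (lithium only in 29)
Why: O-acylation of the lithium alkoxide with angelic anhydride at low temperature is a stereoconservative angeloylation that avoids the nucleophilic catalysts and heat that turn angelate into tiglate, and the E alkene keeps the alkoxide away from the C6 acetate.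

**Compound list**
1 | 2,3-dimethylfuran | Cc1ccoc1C | starting material
2 | (Z)-3-methyl-4-oxopent-2-enal | CC(=O)/C(C)=C\C=O | intermediate
3 | (E)-3-methyl-4-oxopent-2-enal | CC(=O)/C(C)=C/C=O | intermediate
4 | 3-methylbut-1-yne | CC(C)C#C | starting material
5 | pinacolborane | [H]B1OC(C)(C)C(C)(C)O1 | starting material
6 | (E)-4,4,5,5-tetramethyl-2-(3-methylbut-1-en-1-yl)-1,3,2-dioxaborolane | CC(C)/C=C/B1OC(C)(C)C(C)(C)O1 | intermediate
7 | lithium chloromethyl[(E)-3-methylbut-1-enyl](pinacolato)borate | [Li+].ClC[B-]1(/C=C/C(C)C)OC(C)(C)C(C)(C)O1 | intermediate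
8 | (E)-4,4,5,5-tetramethyl-2-(4-methylpent-2-en-1-yl)-1,3,2-dioxaborolane | CC(C)/C=C/CB1OC(C)(C)C(C)(C)O1 | intermediate
9 | O-pinacolboryl ether of 10 | CC(=O)/C(=C/[C@@H]([C@@H](C=C)C(C)C)OB1OC(C)(C)C(C)(C)O1)C | intermediate
10 | (3E,5R,6R)-5-hydroxy-3-methyl-6-(propan-2-yl)octa-3,7-dien-2-one | CC(=O)/C(=C/[C@@H]([C@@H](C=C)C(C)C)O)C | intermediate
11 | (3E,5R,6R)-5-acetoxy-3-methyl-6-(propan-2-yl)octa-3,7-dien-2-one | CC(=O)/C(=C/[C@@H]([C@@H](C=C)C(C)C)OC(C)=O)C | intermediate
12 | (3E,5R,6S)-5-acetoxy-3-methyl-6-(propan-2-yl)-8-(4,4,5,5-tetramethyl-1,3,2-dioxaborolan-2-yl)oct-3-en-2-one | CC(=O)/C(=C/[C@@H]([C@@H](CCB1OC(C)(C)C(C)(C)O1)C(C)C)OC(C)=O)C | intermediate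
13 | (3E,5R,6S)-5-acetoxy-8-hydroxy-3-methyl-6-(propan-2-yl)oct-3-en-2-one | CC(=O)/C(=C/[C@@H]([C@@H](CCO)C(C)C)OC(C)=O)C | intermediate
14 | (3E,5R,6S)-5-acetoxy-8-iodo-3-methyl-6-(propan-2-yl)oct-3-en-2-one | CC(=O)/C(=C/[C@@H]([C@@H](CCI)C(C)C)OC(C)=O)C | intermediate
15 | propyne | CC#C | starting material
16 | (Z)-2-bromoprop-1-enyldibromoborane | C/C(Br)=C/B(Br)Br | intermediate
17 | (Z)-2-(2-bromoprop-1-en-1-yl)-4,4,5,5-tetramethyl-1,3,2-dioxaborolane | C/C(Br)=C/B1OC(C)(C)C(C)(C)O1 | intermediate
18 | alkylzinc iodide from 14 (zinc on C9) | CC(=O)/C(=C/[C@@H]([C@@H](CC[Zn]I)C(C)C)OC(C)=O)C | intermediate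
19 | (3E,5R,6S,9Z)-5-acetoxy-3,9-dimethyl-6-(propan-2-yl)-10-(4,4,5,5-tetramethyl-1,3,2-dioxaborolan-2-yl)deca-3,9-dien-2-one | CC(=O)/C(=C/[C@@H]([C@@H](CC/C(C)=C\B1OC(C)(C)C(C)(C)O1)C(C)C)OC(C)=O)C | intermediate
20 | 1-trifluoroacetyl derivative of 19 (drawn as the 1,3-diketone) | FC(F)(F)C(=O)CC(=O)/C(=C/[C@@H]([C@@H](CC/C(C)=C\B1OC(C)(C)C(C)(C)O1)C(C)C)OC(C)=O)C | intermediate
21 | (3E,5R,6S,9Z)-5-acetoxy-1-diazo-3,9-dimethyl-6-(propan-2-yl)-10-(4,4,5,5-tetramethyl-1,3,2-dioxaborolan-2-yl)deca-3,9-dien-2-one | [N-]=[N+]=CC(=O)/C(=C/[C@@H]([C@@H](CC/C(C)=C\B1OC(C)(C)C(C)(C)O1)C(C)C)OC(C)=O)C | intermediate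
22 | potassium [(1Z,5S,6R,7E)-6-acetoxy-10-diazo-2,8-dimethyl-9-oxo-5-(propan-2-yl)deca-1,7-dien-1-yl]trifluoroborate | [K+].[N-]=[N+]=CC(=O)/C(=C/[C@@H]([C@@H](CC/C(C)=C\[B-](F)(F)F)C(C)C)OC(C)=O)C | intermediate
23 | alkenyldifluoroborane from 22 | [N-]=[N+]=CC(=O)/C(=C/[C@@H]([C@@H](CC/C(C)=C\B(F)F)C(C)C)OC(C)=O)C | intermediate
24 | eleven-membered cyclic diazonium borate (boron bridges C1 and C2; C2 configuration open) | O=C1C([N+]#N)[B-](F)(F)/C=C(/C)CC[C@@H](C(C)C)[C@@H](OC(C)=O)/C=C/1C | intermediate
25 | 2-(difluoroboryl) derivative of 26 (boron on C2; C2 configuration open) | O=C1C(B(F)F)/C=C(/C)CC[C@@H](C(C)C)[C@@H](OC(C)=O)/C=C/1C | intermediate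
26 | (1R,2E,6Z,10S)-3,7-dimethyl-4-oxo-10-(propan-2-yl)cyclodeca-2,6-dien-1-yl acetate (6R,7S-6-acetoxygermacra-1(10)Z,4E-dien-3-one) | O=C1C/C=C(/C)CC[C@@H](C(C)C)[C@@H](OC(C)=O)/C=C/1C | intermediate
27 | O-catecholboryl ether of 28 | c1ccc2OB(O[C@H]3C/C=C(/C)CC[C@@H](C(C)C)[C@@H](OC(C)=O)/C=C/3C)Oc2c1 | intermediate
28 | (1R,2E,4S,6Z,10S)-4-hydroxy-3,7-dimethyl-10-(propan-2-yl)cyclodeca-2,6-dien-1-yl acetate | O[C@H]1C/C=C(/C)CC[C@@H](C(C)C)[C@@H](OC(C)=O)/C=C/1C | intermediate
29 | lithium alkoxide of 28 | [Li+].[O-][C@H]1C/C=C(/C)CC[C@@H](C(C)C)[C@@H](OC(C)=O)/C=C/1C | intermediate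
30 | (1S,2E,4R,5S,8Z)-4-acetoxy-2,8-dimethyl-5-(propan-2-yl)cyclodeca-2,8-dien-1-yl (2Z)-2-methylbut-2-enoate (CNP0306415.2) | C/C=C(/C)C(=O)O[C@H]1C/C=C(/C)CC[C@@H](C(C)C)[C@@H](OC(C)=O)/C=C/1C | target

Total step count: 14.
Longest linear sequence: 12 (steps 2, 3, 4, 5, 6, 7, 9, 10, 11, 12, 13, 14).

**Steps most likely to fail**

1. Step 12 (Proposed new method). Three things may go wrong: borate formation between molecules followed by oligomerisation, transfer of the alkenyl group to C5 of the enone with closure of a seven-membered ring, or acid-induced loss of the diazo group before it reaches boron. The fallback uses known chemistry and sets out from 21. Aqueous HBr in Et2O at 0 °C should turn the diazoketone into the bromomethyl ketone F1. An intramolecular Suzuki–Miyaura coupling of the α-bromoketone with the Z-alkenylboronate (Pd(OAc)2, P(o-tolyl)3, K3PO4, THF/H2O, high dilution, rt to 40 °C) should then close the same C1–C2 bond with retention. The fallback comes back to the route at 26, and steps 11 and 12 are not needed.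

2. Step 13. The medium ring exposes mainly the peripheral face of the carbonyl group, so ring control may oppose the catalyst and facial selectivity may be poor. The fallback sets out from 26. A Luche reduction (NaBH4, CeCl3·7H2O, MeOH, −78 °C) is run under pure ring control. If it delivers the C3 epimer, the (1R,2E,4R,6Z,10S)-alcohol F4, a Mitsunobu esterification with angelic acid (PPh3, DIAD, toluene, 0 °C) should install the angelate with inversion. The fallback comes back to the route at 30.

3. Step 11. The diazo group may be lost by protonation in the weakly acidic fluoride medium. The fallback reverses the order of events and sets out from 19. KHF2 in MeOH/H2O should give the potassium trifluoroborate methyl ketone F2, which tolerates amide bases. The detrifluoroacetylative diazo transfer is then run on this salt through the trifluoroacetyl ketone trifluoroborate F3, with purification by trituration. The fallback comes back to the route at 22.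

**Further compounds**
F1 | step 12 | (3E,5R,6S,9Z)-5-acetoxy-1-bromo-3,9-dimethyl-6-(propan-2-yl)-10-(4,4,5,5-tetramethyl-1,3,2-dioxaborolan-2-yl)deca-3,9-dien-2-one | BrCC(=O)/C(=C/[C@@H]([C@@H](CC/C(C)=C\B1OC(C)(C)C(C)(C)O1)C(C)C)OC(C)=O)C
F2 | step 11 | potassium [(1Z,5S,6R,7E)-6-acetoxy-2,8-dimethyl-9-oxo-5-(propan-2-yl)deca-1,7-dien-1-yl]trifluoroborate | [K+].CC(=O)/C(=C/[C@@H]([C@@H](CC/C(C)=C\[B-](F)(F)F)C(C)C)OC(C)=O)C
F3 | step 11 | 10-trifluoroacetyl derivative of F2 (drawn as the 1,3-diketone) | [K+].FC(F)(F)C(=O)CC(=O)/C(=C/[C@@H]([C@@H](CC/C(C)=C\[B-](F)(F)F)C(C)C)OC(C)=O)C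
F4 | step 13 | (1R,2E,4R,6Z,10S)-4-hydroxy-3,7-dimethyl-10-(propan-2-yl)cyclodeca-2,6-dien-1-yl acetate | O[C@@H]1C/C=C(/C)CC[C@@H](C(C)C)[C@@H](OC(C)=O)/C=C/1C
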